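The earlier runs and the new flask are simulated for an exercise; scatter was added.

3 questions stand on one flask, and one ratio of the charges serves them.

| flask | substrate | partner | remark | time |
|---|---|---|---|---|
| dusk | 0.10 M | 0.18 M | the very flask that is asked about, followed so far |  |
| autumn | 0.15 M | 0.18 M | run made earlier |  |
| flask | 0.10 M | 0.180 M |  | 6.0 h |

The dusk flask is the one asked about, followed so far, and autumn is an earlier run with more substrate. The dusk flask holds 1.80 equivalents of partner: call this the cover, partner charged over substrate charged. Suppose one partner goes into each target, and reckon with what is left once everything has reacted. A cover above one leaves unused the fraction of the partner equal to one minus the inverse of the cover, and a cover under one leaves the fraction of the substrate equal to one minus the cover short of target. For the dusk flask that leaves 44.4 % of the partner.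

- dusk (time / h: substrate / %, target / %): 0.833: 0.1, 98.6; 1.50: 0.4, 100.2; 2.50: 0, 100.1; 3.00: 0, 99.5
- autumn (time / h: substrate / %, target / %): 1.00: 0, 95.8; 2.00: 0, 99.5; 3.00: 0, 100.3; 4.00: 0, 99.6

(each reading ± 0.3 percentage points)

The readings give substrate and target, and no partner. Dusk has 0.1 % substrate at 0.833 h, and autumn, with a cover of 1.20, reads 100.3 % target at 3.00 h. So your reckoning for the dusk flask is substrate fully reacted and target level with the substrate charged.

- the state of affairs at 6.0 h: stopped, and by what, or still going (the partner has run out first / it is still moving / all of the substrate has reacted)
- how much of the substrate has reacted by 6.0 h
- how much target there is at 6.0 h, in percent of the substrate charged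

- the reaction counts as stopped when no species that holds the substrate changes by six tenths of a point or more over the second half of the time

The forecast reads: all of the substrate has reacted, with 100 % converted and 99.8 % target, and says “The partner isn't limiting”. The flask gives: all of the substrate has reacted, with 100 % converted and 100 % target.

    substrate → intermediate (k = 0.0176 s⁻¹)
    partner + intermediate → target (k = 0.0153 M⁻¹ s⁻¹)

At 6.00 h this flask holds 0 % of its substrate against 44 % of its partner, the 44.4 % the cover gave, with substrate as the limiting reagent. Its slowest mode has a half-life of 0.157 h, short against the 6.0 h asked. A neighbour flask is charged with 0.072 M of partner, a cover of 0.720 equiv: at 6.00 h it holds 0 % of its partner and 28.0 % as intermediate, the 28.0 % that one minus the cover gave, and its target stands at 72.0 %.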